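**Plan**

- Cuts, in retrosynthetic order: the sixteen O-benzyl bonds; the ether bond from the central ring C to the pyrogallol ring E; the two ether bonds from ring C to the inner rings B and D, both in one operation; the biaryl bond inside each arm (A–B, identical to F–D).
- Enabling feature: ring C carries oxygen on C1, C2, C3 and C5, with the C2 and C5 oxygens para to each other and the same biaryl ether on C1 and C3. Ring C is therefore a masked 2,6-bis(aryloxy)-1,4-benzoquinone on the mirror plane, and both arms can be delivered as one phenoxide to C2 and C6 of 2,6-dichloro-1,4-benzoquinone.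
- Forward, arm: phloroglucinol tribenzyl ether is iodinated, part of the iodide is converted into its pinacol boronate and cross-coupled with the rest to the symmetric biaryl, which is formylated once and oxidised (Dakin) to a phenol whose OH sits between two benzyloxy groups.
- Forward, assembly: two arm phenoxides add to the dichloroquinone; the quinone is reduced, the unhindered OH benzylated, the hindered OH arylated with the ring E iodide, and all benzyl groups removed. No ring is constructed.
- Stereochemistry: the target has no stereocentre, and the two biaryl axes are not stereogenic because rings A and F are symmetric 2,4,6-trioxygenated phenyl groups; nothing needs to be controlled.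

Key step: step 6

Conventions and assumption: rings A and F are the terminal 2,4,6-trihydroxyphenyl rings, B and D the inner rings bearing the ether oxygen, C the central ring, E the 3,4,5-trihydroxyphenyl ring. "Ar" means 2,4,6-tris(benzyloxy)-3-[2,4,6-tris(benzyloxy)phenyl]phenyl, and Bn means benzyl. Compounds 1, 9 and 14 are taken as purchasable. The iodide made in step 1 is divided: a little more than half goes into step 2, the rest is kept for step 3.

**Route**

Step 1
Reactants: 1 1,3,5-tris(benzyloxy)benzene
Product: 2 1,3,5-tris(benzyloxy)-2-iodobenzene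
Conditions: NIS (1.0 equiv), CH2Cl2/MeCN, 0 °C to rt, dark
Reagents that add atoms: N-iodosuccinimide, O=C1CCC(=O)N1I
Why: Electrophilic aromatic iodination of a phloroglucinol triether whose three ring C–H positions are equivalent, so one equivalent of reagent should stop at the monoiodide because the iodine hinders and slightly deactivates the ring towards a second substitution.

Step 2
Reactants: 2 1,3,5-tris(benzyloxy)-2-iodobenzene
Product: 3 2-[2,4,6-tris(benzyloxy)phenyl]-4,4,5,5-tetramethyl-1,3,2-dioxaborolane
Conditions: HBpin (1.5 equiv), PdCl2(MeCN)2 (2 mol%), SPhos (8 mol%), Et3N (3 equiv), 1,4-dioxane, 80 °C, argon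
Reagents that add atoms: pinacolborane, CC1(C)OBOC1(C)C
Why: Palladium-catalysed Miyaura-type borylation of an aryl iodide with pinacolborane, in which zerovalent palladium formed in the flask inserts into the C–I bond and the bulky biarylphosphine SPhos allows boron transfer at a carbon flanked by two alkoxy groups, while any hydrodeiodination merely returns compound 1 for re-iodination.

Step 3
Reactants: 2 1,3,5-tris(benzyloxy)-2-iodobenzene; 3 2-[2,4,6-tris(benzyloxy)phenyl]-4,4,5,5-tetramethyl-1,3,2-dioxaborolane
Product: 4 2,2',4,4',6,6'-hexakis(benzyloxy)biphenyl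
Conditions: 2 (1.0 equiv), 3 (1.3 equiv), Pd(OAc)2 (5 mol%), SPhos (10 mol%), K3PO4 (3 equiv), toluene/H2O (10:1), 100 °C, argon
Reagents that add atoms: none
Why: Suzuki–Miyaura cross-coupling under SPhos ligation, a catalyst system suited to partners that are di-ortho-substituted on both sides, should form the tetra-ortho-oxygenated biaryl bond, and because both partners carry the same aryl group any homocoupling of either one also gives 4 while protodeboronation only returns compound 1.

Step 4
Reactants: 4 2,2',4,4',6,6'-hexakis(benzyloxy)biphenyl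
Product: 6 2,4,6-tris(benzyloxy)-3-[2,4,6-tris(benzyloxy)phenyl]benzaldehyde, via aryl dimethyliminium chloride 5 (not isolated)
Conditions: POCl3/DMF (0.7 equiv each, premixed), ClCH2CH2Cl, 0 to 40 °C; then aq NaOAc
Reagents that add atoms: N,N-dimethylformamide, CN(C)C=O; water, O
Why: Vilsmeier–Haack formylation at one of the four equivalent ring C–H positions, each flanked by two benzyloxy groups, with the chloroiminium reagent as the limiting component so that the monoaldehyde should dominate and unreacted 4 is recovered and recycled.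

Step 5
Reactants: 6 2,4,6-tris(benzyloxy)-3-[2,4,6-tris(benzyloxy)phenyl]benzaldehyde
Product: 8 2,4,6-tris(benzyloxy)-3-[2,4,6-tris(benzyloxy)phenyl]phenol (ArOH), via aryl formate 7 (not isolated)
Conditions: mCPBA (1.3 equiv), CH2Cl2, 0 °C to rt; then K2CO3 (0.2 equiv), MeOH/THF, 0 °C, argon
Reagents that add atoms: 3-chloroperbenzoic acid, O=C(OO)c1cccc(Cl)c1
Why: Baeyer–Villiger oxidation of an electron-rich aldehyde (Dakin-type), in which the 2,6-dialkoxyaryl group migrates in preference to hydrogen to give formate 7, whose mild methanolysis frees a hydroxyl exactly between two benzyloxy groups without any protecting-group differentiation.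

Step 6
Reactants: 8 2,4,6-tris(benzyloxy)-3-[2,4,6-tris(benzyloxy)phenyl]phenol (ArOH); 9 2,6-dichloro-1,4-benzoquinone
Product: 11 2,6-bis(aryloxy)-1,4-benzoquinone (aryl = Ar), via 2-aryloxy-6-chloro-1,4-benzoquinone 10 (not isolated)
Conditions: 8 (2.15 equiv), Cs2CO3 (2.5 equiv), MeCN/THF, argon, 0 °C; 9 (1.0 equiv) added last, dropwise; 0 °C to rt
Reagents that add atoms: none
Why: The cesium phenoxide of 8 adds through oxygen to C2 of 9, the chlorine-bearing carbon beta to the C4 carbonyl, and the enolate so formed ejects chloride to give chloroquinone 10; the same addition–elimination at C6, beta to the same carbonyl, gives 11, so two C–O bonds form, two chlorides leave, no ring closes and no stereocentre arises. The closest known reaction type is nucleophilic vinylic substitution of halo-1,4-benzoquinones and halonaphthoquinones by phenoxides, here run twice in one flask with a 2,6-bis(benzyloxy)phenoxide that is more hindered and more electron-rich than the usual partners. The step needs ipso attack at C–Cl rather than conjugate addition at the C–H carbons C3 and C5, and O-arylation rather than C-arylation. Addition at C–H has no leaving group, is reversible and would need an oxidant to become productive, whereas loss of chloride makes the ipso path irreversible; both ortho positions and the para position of the phenoxide carry benzyloxy groups, so only the oxygen can give a stable product. The quinone is a strong enough acceptor that the two most crowded ether bonds of the target should form near room temperature without a metal; the competing process, single-electron transfer from the phenoxide to the quinone, is held back by the mild base, the low temperature, exclusion of oxygen and slow addition of the quinone.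

Step 7
Reactants: 11 2,6-bis(aryloxy)-1,4-benzoquinone
Product: 12 2,6-bis(aryloxy)benzene-1,4-diol
Conditions: Na2S2O4 (excess), EtOAc/H2O, rt, argon
Reagents that add atoms: none
Why: Two-electron reduction of a 1,4-benzoquinone to its hydroquinone by dithionite, a routine two-phase operation that touches neither the aryl ethers nor the benzyl ethers.

Step 8
Reactants: 12 2,6-bis(aryloxy)benzene-1,4-diol
Product: 13 4-(benzyloxy)-2,6-bis(aryloxy)phenol
Conditions: BnBr (1.0 equiv), K2CO3 (1.1 equiv), acetone, rt, argon
Reagents that add atoms: benzyl bromide, BrCc1ccccc1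
Why: Williamson etherification with one equivalent of benzyl bromide, expected to be regioselective because the C4 hydroxyl lies between two ring hydrogens whereas the C1 hydroxyl is buried between two bulky aryloxy groups, in line with the usual 4-O-alkylation of 2,6-disubstituted hydroquinones.

Step 9
Reactants: 14 5-iodo-1,2,3-trimethoxybenzene
Product: 16 5-iodobenzene-1,2,3-triol, via 5-iodo-1,2,3-tris(dibromoboryloxy)benzene 15 (not isolated)
Conditions: BBr3 (4 equiv), CH2Cl2, −78 °C to rt; then H2O, 0 °C
Reagents that add atoms: none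
Why: Lewis-acid ether cleavage with BBr3 (bromide attacks the methyl group of the boron-complexed ether), which should remove all three methyl groups at low temperature without touching the aryl iodide.

Step 10
Reactants: 16 5-iodobenzene-1,2,3-triol
Product: 17 1,2,3-tris(benzyloxy)-5-iodobenzene
Conditions: BnBr (3.6 equiv), K2CO3 (4 equiv), DMF, rt to 50 °C, argon
Reagents that add atoms: benzyl bromide, BrCc1ccccc1
Why: Williamson etherification of all three phenols with excess benzyl bromide, the standard tribenzylation of pyrogallol derivatives, carried out on the crude air-sensitive triol so that the last intermediate carries a single type of protecting group.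

Step 11
Reactants: 13 4-(benzyloxy)-2,6-bis(aryloxy)phenol; 17 1,2,3-tris(benzyloxy)-5-iodobenzene
Product: 18 5-(benzyloxy)-1,3-bis(aryloxy)-2-[3,4,5-tris(benzyloxy)phenoxy]benzene (hexadeca-O-benzyl ether of the target)
Conditions: 17 (1.5 equiv), CuI (10 mol%), picolinic acid (20 mol%), K3PO4 (2 equiv), DMSO, 90 °C, argon
Reagents that add atoms: none
Why: Ullmann-type diaryl ether synthesis catalysed by monovalent copper (CuI) with picolinic acid, the variant suited to ortho-disubstituted phenols, with all the hindrance placed on the phenol while iodide 17 has two free ortho positions.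

Step 12
Reactants: 18 5-(benzyloxy)-1,3-bis(aryloxy)-2-[3,4,5-tris(benzyloxy)phenoxy]benzene
Product: 19 CNP0279880.0, 3,5-bis[2,4,6-trihydroxy-3-(2,4,6-trihydroxyphenyl)phenoxy]-4-(3,4,5-trihydroxyphenoxy)phenol
Conditions: H2 (1 atm), Pd(OH)2/C, degassed THF/MeOH, rt; filtration and concentration under argon
Reagents that add atoms: none
Why: Heterogeneous catalytic hydrogenolysis of benzyl aryl ethers, which should cleave all sixteen O–CH2Ph bonds while the diaryl ether and biaryl bonds are inert, and no stereocentre is involved.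

**Compound list**

1 | 1,3,5-tris(benzyloxy)benzene | O(Cc1ccccc1)c1cc(OCc2ccccc2)cc(OCc2ccccc2)c1 | starting material
2 | 1,3,5-tris(benzyloxy)-2-iodobenzene | Ic1c(OCc2ccccc2)cc(OCc2ccccc2)cc1OCc1ccccc1 | intermediate
3 | 2-[2,4,6-tris(benzyloxy)phenyl]-4,4,5,5-tetramethyl-1,3,2-dioxaborolane | CC1(C)OB(OC1(C)C)c1c(OCc2ccccc2)cc(OCc2ccccc2)cc1OCc1ccccc1 | intermediate
4 | 2,2',4,4',6,6'-hexakis(benzyloxy)biphenyl | C(Oc1cc(OCc2ccccc2)c(-c2c(OCc3ccccc3)cc(OCc3ccccc3)cc2OCc2ccccc2)c(OCc2ccccc2)c1)c1ccccc1 | intermediate
5 | {2,4,6-tris(benzyloxy)-3-[2,4,6-tris(benzyloxy)phenyl]benzylidene}dimethylammonium chloride | C[N+](C)=Cc1c(OCc2ccccc2)cc(OCc2ccccc2)c(-c2c(OCc3ccccc3)cc(OCc3ccccc3)cc2OCc2ccccc2)c1OCc1ccccc1.[Cl-] | intermediate (not isolated)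
6 | 2,4,6-tris(benzyloxy)-3-[2,4,6-tris(benzyloxy)phenyl]benzaldehyde | O=Cc1c(OCc2ccccc2)cc(OCc2ccccc2)c(-c2c(OCc3ccccc3)cc(OCc3ccccc3)cc2OCc2ccccc2)c1OCc1ccccc1 | intermediate
7 | 2,4,6-tris(benzyloxy)-3-[2,4,6-tris(benzyloxy)phenyl]phenyl formate | O=COc1c(OCc2ccccc2)cc(OCc2ccccc2)c(-c2c(OCc3ccccc3)cc(OCc3ccccc3)cc2OCc2ccccc2)c1OCc1ccccc1 | intermediate (not isolated)
8 | 2,4,6-tris(benzyloxy)-3-[2,4,6-tris(benzyloxy)phenyl]phenol (ArOH) | Oc1c(OCc2ccccc2)cc(OCc2ccccc2)c(-c2c(OCc3ccccc3)cc(OCc3ccccc3)cc2OCc2ccccc2)c1OCc1ccccc1 | intermediate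
9 | 2,6-dichloro-1,4-benzoquinone | O=C1C=C(Cl)C(=O)C(Cl)=C1 | starting material
10 | 2-(aryloxy)-6-chloro-1,4-benzoquinone (aryl = Ar) | O=C1C=C(Cl)C(=O)C(Oc2c(OCc3ccccc3)cc(OCc3ccccc3)c(-c3c(OCc4ccccc4)cc(OCc4ccccc4)cc3OCc3ccccc3)c2OCc2ccccc2)=C1 | intermediate (not isolated)
11 | 2,6-bis(aryloxy)-1,4-benzoquinone (aryl = Ar) | O=C1C=C(Oc2c(OCc3ccccc3)cc(OCc3ccccc3)c(-c3c(OCc4ccccc4)cc(OCc4ccccc4)cc3OCc3ccccc3)c2OCc2ccccc2)C(=O)C(Oc2c(OCc3ccccc3)cc(OCc3ccccc3)c(-c3c(OCc4ccccc4)cc(OCc4ccccc4)cc3OCc3ccccc3)c2OCc2ccccc2)=C1 | intermediate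
12 | 2,6-bis(aryloxy)benzene-1,4-diol (aryl = Ar) | Oc1cc(Oc2c(OCc3ccccc3)cc(OCc3ccccc3)c(-c3c(OCc4ccccc4)cc(OCc4ccccc4)cc3OCc3ccccc3)c2OCc2ccccc2)c(O)c(Oc2c(OCc3ccccc3)cc(OCc3ccccc3)c(-c3c(OCc4ccccc4)cc(OCc4ccccc4)cc3OCc3ccccc3)c2OCc2ccccc2)c1 | intermediate
13 | 4-(benzyloxy)-2,6-bis(aryloxy)phenol (aryl = Ar) | Oc1c(Oc2c(OCc3ccccc3)cc(OCc3ccccc3)c(-c3c(OCc4ccccc4)cc(OCc4ccccc4)cc3OCc3ccccc3)c2OCc2ccccc2)cc(OCc2ccccc2)cc1Oc1c(OCc2ccccc2)cc(OCc2ccccc2)c(-c2c(OCc3ccccc3)cc(OCc3ccccc3)cc2OCc2ccccc2)c1OCc1ccccc1 | intermediate
14 | 5-iodo-1,2,3-trimethoxybenzene | COc1cc(I)cc(OC)c1OC | starting material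
15 | 5-iodo-1,2,3-tris(dibromoboryloxy)benzene | BrB(Br)Oc1cc(I)cc(OB(Br)Br)c1OB(Br)Br | intermediate (not isolated)
16 | 5-iodobenzene-1,2,3-triol | Oc1cc(I)cc(O)c1O | intermediate
17 | 1,2,3-tris(benzyloxy)-5-iodobenzene | Ic1cc(OCc2ccccc2)c(OCc2ccccc2)c(OCc2ccccc2)c1 | intermediate
18 | 5-(benzyloxy)-1,3-bis(aryloxy)-2-[3,4,5-tris(benzyloxy)phenoxy]benzene (aryl = Ar) | c1c(OCc2ccccc2)c(OCc2ccccc2)c(OCc2ccccc2)cc1Oc1c(Oc2c(OCc3ccccc3)cc(OCc3ccccc3)c(-c3c(OCc4ccccc4)cc(OCc4ccccc4)cc3OCc3ccccc3)c2OCc2ccccc2)cc(OCc2ccccc2)cc1Oc1c(OCc2ccccc2)cc(OCc2ccccc2)c(-c2c(OCc3ccccc3)cc(OCc3ccccc3)cc2OCc2ccccc2)c1OCc1ccccc1 | intermediate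
19 | CNP0279880.0, 3,5-bis[2,4,6-trihydroxy-3-(2,4,6-trihydroxyphenyl)phenoxy]-4-(3,4,5-trihydroxyphenoxy)phenol | Oc1cc(O)c(-c2c(O)cc(O)c(Oc3cc(O)cc(Oc4c(O)cc(O)c(-c5c(O)cc(O)cc5O)c4O)c3Oc3cc(O)c(O)c(O)c3)c2O)c(O)c1 | target

**Count and risks**

Total step count: 12. Longest linear sequence: 10 steps (steps 1 to 8, 11 and 12, from compound 1 to compound 19); steps 9 and 10 form the short branch to the ring E iodide.

Steps most likely to fail:

1. Step 6. The very electron-rich phenoxide may transfer an electron to the quinone faster than it adds, so that the arm is oxidatively degraded and the quinone reduced. The reaction may also stall after the first substitution, because the aryloxy group lowers the electrophilicity of 10. The fallback sets out from compound 8 and rejoins the route at compound 13, so that steps 7 and 8 are bypassed as well. Commercial 2,6-difluoro-4-hydroxybenzaldehyde would be benzylated (BnBr, K2CO3, DMF) to 4-(benzyloxy)-2,6-difluorobenzaldehyde F1. Both fluorines, each ortho to the formyl group, would then be displaced by the phenoxide of 8 in a twofold SNAr reaction (Cs2CO3, DMSO, 100 to 120 °C) to give 4-(benzyloxy)-2,6-bis(aryloxy)benzaldehyde F2. Baeyer–Villiger oxidation with mCPBA to 4-(benzyloxy)-2,6-bis(aryloxy)phenyl formate F3, followed by catalytic methanolysis (K2CO3, MeOH), would deliver phenol 13 with the hindered hydroxyl already in place.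

2. Step 11. The phenol oxygen of 13 is shielded by two very large aryloxy groups, so formation or reductive elimination of the copper phenoxide may be too slow and reduction of iodide 17 may take over. The fallback sets out from compound 17 and rejoins the route at compound 18, replacing copper catalysis by a metal-free arylation with a trivalent iodine reagent. Iodide 17 would be treated in one pot with mCPBA, TsOH·H2O and 1,3,5-trimethoxybenzene (MeCN, rt) to give [3,4,5-tris(benzyloxy)phenyl](2,4,6-trimethoxyphenyl)iodonium tosylate F4. Reaction of F4 with the potassium phenoxide of 13 (K2CO3, toluene, rt to 50 °C) should transfer the tris(benzyloxy)phenyl group to oxygen, the more electron-rich trimethoxyphenyl group acting as the ligand that stays on iodine, and give 18.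

3. Step 3. Protodeboronation of the 2,6-dialkoxyarylboronate under the basic aqueous conditions may outrun transmetalation at the crowded palladium centre, so that compound 1 is returned instead of the tetra-ortho-oxygenated biaryl. The fallback sets out from compound 2 and rejoins the route at compound 4, replacing the palladium cross-coupling by a copper-mediated reductive homocoupling that needs no boron partner. Iodide 2 alone would be heated with activated copper powder (DMF, 150 °C, argon). Oxidative addition should give 2,4,6-tris(benzyloxy)phenylcopper F5, which would couple with a second molecule of 2 in a classical Ullmann reaction to give biaryl 4.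

**Further compounds**

F1 | step 6 | 4-(benzyloxy)-2,6-difluorobenzaldehyde | O=Cc1c(F)cc(OCc2ccccc2)cc1F
F2 | step 6 | 4-(benzyloxy)-2,6-bis(aryloxy)benzaldehyde (aryl = Ar) | O=Cc1c(Oc2c(OCc3ccccc3)cc(OCc3ccccc3)c(-c3c(OCc4ccccc4)cc(OCc4ccccc4)cc3OCc3ccccc3)c2OCc2ccccc2)cc(OCc2ccccc2)cc1Oc1c(OCc2ccccc2)cc(OCc2ccccc2)c(-c2c(OCc3ccccc3)cc(OCc3ccccc3)cc2OCc2ccccc2)c1OCc1ccccc1
F3 | step 6 | 4-(benzyloxy)-2,6-bis(aryloxy)phenyl formate (aryl = Ar) | O=COc1c(Oc2c(OCc3ccccc3)cc(OCc3ccccc3)c(-c3c(OCc4ccccc4)cc(OCc4ccccc4)cc3OCc3ccccc3)c2OCc2ccccc2)cc(OCc2ccccc2)cc1Oc1c(OCc2ccccc2)cc(OCc2ccccc2)c(-c2c(OCc3ccccc3)cc(OCc3ccccc3)cc2OCc2ccccc2)c1OCc1ccccc1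
F4 | step 11 | [3,4,5-tris(benzyloxy)phenyl](2,4,6-trimethoxyphenyl)iodonium 4-methylbenzenesulfonate | COc1cc(OC)c([I+]c2cc(OCc3ccccc3)c(OCc3ccccc3)c(OCc3ccccc3)c2)c(OC)c1.Cc1ccc(cc1)S(=O)(=O)[O-]
F5 | step 3 | 2,4,6-tris(benzyloxy)phenylcopper | [Cu]c1c(OCc2ccccc2)cc(OCc2ccccc2)cc1OCc1ccccc1
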